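## Structural features

Aikupikoxide D is a C14 chain (C1 ester carbon to C14 carbinol carbon) whose carbons C3–C6 are closed by an O2–O1 bridge into a 1,2-dioxane (O2 on C3, O1 on C6). C3 carries a hydrogen and the C2 propanoate arm. C6 is fully substituted, with a methyl group and the C7–C14 arm, and the two arms are cis on the ring. The exocyclic stereocentre C2 stands directly next to C3, while C6 is related to C3 only across the ring. The side chain holds a C9 ketone conjugated to an exocyclic C10 methylene and ends in the tertiary C14 alcohol. The fragile groups are: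
- the O–O bond, which is sensitive to reducing agents, low-valent metals, strong nucleophiles and bases (C3–H can trigger Kornblum–DeLaMare fragmentation);
- C2–H, which is α to the ester and β to a peroxide oxygen, so it can epimerise or open the ring by E1cB;
- the enone, a Michael acceptor.

The real difficulty is making the peroxide ring with a C–O bond at the quaternary C6, with C3/C6 cis and in the right sense relative to C2, and then finishing the chain without breaking O–O. The chosen key step uses the fact that C3–C4–C5–C6 is a four-carbon unit whose termini hold the two atoms of one O2 molecule on the same ring face. That is the pattern of a suprafacial [4+2] adduct of O2 with a (3E,5E)-diene.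

## Logic of the disconnections

**28 ⇒ 27.** The exocyclic C10=CH2 bond is cut. The α-methylene ketone is the most reactive group, so it is made last, by Horner–Wadsworth–Emmons methylenation with a one-carbon aldehyde. The gain is that the enone becomes a robust β-ketophosphonate that also fixes the site (C10, not C8). The forward step must use a base too weak to touch C2–H of the β-peroxy ester.

**27 ⇒ 26 ⇒ 25 ⇒ 24 ⇒ 23.** No skeletal bond is cut; the ester O–CH3 bond, the oxidation levels of C1 and C9, and two O–Si bonds are retraced. C2–H becomes acidic only at the aldehyde or ester level, so C1 stays a silyl ether until all strongly basic chemistry is over. The gain is that one fluoride step frees both alcohols and one oxidation serves C9 and C1 together. The demand is that 25 is oxidised on without epimerisation at C2 or ring opening.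

**23 ⇒ 16 + 21 (through 22).** The C9–C10 bond is cut, splitting the side chain at the future carbonyl. The phosphoryl group first stabilises the carbanion and later drives the methylenation, so it does double duty, and the route becomes convergent. The demand is that 22 adds to the aldehyde much faster than it attacks the O–O bond or C3–H.

**21 ⇒ 20 ⇒ 19 ⇒ 17 (through 18).** The C10–P bond, the O–Si bond and the two C14–CH3 bonds are cut. This reduces the C10–C14 piece to a commercial bromo ester. The forward steps need carbonyl addition to outrun substitution of the bromide, and the tertiary alcohol must be masked before carbanion chemistry.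

**16 ⇒ 15 ⇒ 14.** The C9 aldehyde is masked as its acetal, and a C4=C5 double bond is added back to expose the cycloaddition retron. The forward reduction must deliver H2 to C4=C5 without cleaving O–O, which points to diimide.

**14 ⇒ 12 + 13.** The O2–C3 and O1–C6 bonds are cut together, which opens the ring and removes two stereocentres in one move. The relative configuration is encoded in the diene geometry. The demands are (3E,5E) geometry, [4+2] rather than ene reactivity, and face selection by C2 alone, which is the weak point. The silyl ether and the acetal of 12 are kept because both are inert to singlet oxygen and the aryl silyl group eases separation of the facial isomers.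

**12 ⇒ 5 + 10 (through 11).** The C3=C4 bond is cut by a Julia–Kocienski disconnection, with the sulfone on the C1–C3 piece and the aldehyde on the C4–C9 piece. In this polarity the C2 stereocentre is never α to a carbonyl, and no allyl anion is formed across C5=C6, so both the configuration at C2 and the trisubstituted alkene geometry are protected. The demand is E-selectivity at C3=C4.

**5 ⇒ 4 ⇒ 3 ⇒ 2 ⇒ 1.** The C3–S bond, the sulfone oxygens, the ester oxidation level and the O–Si bond are retraced. This leads to a chiral-pool hydroxy ester that already holds C2; no step touches that centre.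

**10 ⇒ 9 ⇒ 8 ⇒ 6 (through 7).** The aldehyde and acetal functions are retraced to an acetate and a C=C bond. The E trisubstituted alkene is bought ready-made in 6. The demand is ozonolysis of only the distal, more electron-rich alkene.

## Other disconnections considered

**Alternative 1:** The O2–C3 bond alone is cut. In the forward step the anion of the tertiary C6 hydroperoxide of the cis-β-lactone A2 attacks the lactone alkyl carbon C3 in a 6-exo-tet substitution with inversion, giving the dioxane acid A1.
- In favour: the C2/C3 relationship comes from well-controlled aldol/β-lactone chemistry and is transferred stereospecifically. C6 would be set independently by epoxy-alcohol chemistry. C1 emerges directly as the acid.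
- Better than the chosen plan: stereocontrol (no facial-selectivity question) and the C1 oxidation level.
- Against: a free tertiary hydroperoxide must displace at an α-branched secondary carbon. The peroxide anion can instead attack the acyl carbon, and the β-lactone can eliminate or decarboxylate. A1 carries oxygen at C7 and C8, so the chain must be cut back and rebuilt by olefination and a further alkene saturation before C9–C14 are in place.
- Comparison: the mechanism is an ionic substitution with several competing pathways, against a single pericyclic event. The step count after ring closure is clearly higher than from 14.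

**Alternative 2:** The O1–C6 bond is cut. In the forward step the C3 hydroperoxide of A4, unmasked by acid just before use, opens the trisubstituted epoxide at its tertiary carbon C6 in a 6-exo closure with inversion, giving the diol A3.
- In favour: C6 derives from a Sharpless epoxidation of an E-allylic alcohol, so its configuration is reagent-controlled. Attack at the tertiary carbon is electronically matched under acid. No ene pathway exists.
- Equal to the chosen plan: A3 has the same C1 silyl ether as 15, so later C1 handling is the same.
- Better than the chosen plan: stereocontrol at C3 and C6, since both are set by reagents.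
- Against: a configurationally defined secondary hydroperoxide next to C2 is needed, and its making by substitution competes with elimination. Cationic character at C6 can erode the inversion. Several intermediates are free hydroperoxides. The C7–C8 diol of A3 again forces cleavage and re-extension of the chain.
- Comparison: more steps than the chosen plan, both before and after ring closure.

**Alternative 3:** The C4=C5 bond is cut. In the forward step the second-generation Grubbs catalyst joins the two vinyl groups of the bis-allylic peroxide A6, giving the dihydrodioxine A5.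
- In favour: the ring closure creates no stereocentre, so no face has to be chosen. A5 already carries the C1 methyl ester, which saves the late C1 deprotection and oxidations; this is better than the chosen plan.
- Equal to the chosen plan: A5 is the same ring type as 14, so the diimide saturation is shared.
- Against: the difficulty moves into A6, an unsymmetrical tertiary–secondary dialkyl peroxide with both carbinol centres defined, for which no general stereocontrolled synthesis exists (substitution at a secondary allylic carbon competes with allylic transposition and ionisation). Ruthenium carbenes and hydrides can degrade peroxides. C9 of A5 is only at the alcohol level, costing a deprotection and an oxidation. The ester is present during the basic C9–C10 bond formation, exposing C2–H.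
- Comparison: better at the C1 end, equal in ring saturation, worse in substrate access and in late-stage base tolerance.

Key step: step 9

Remark: atoms carry the target chain numbers C1–C14 throughout, and ring locants 3 and 6 coincide with C3 and C6. CIP labels at C2 and C6 change along the route only because substituent priorities change; no stereocentre is inverted.

Assumption: the C9 and C10 centres made in step 15 are carried as a mixture, since C9 is destroyed in step 17 and C10 in step 20.

## Route

Step 1
Reactants: 1 methyl (2R)-3-hydroxy-2-methylpropanoate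
Product: 2 methyl (2R)-3-[(tert-butyldiphenylsilyl)oxy]-2-methylpropanoate
Conditions: t-BuPh2SiCl, imidazole, CH2Cl2, 0 °C → rt
Reagents that add atoms: tert-butyl(chloro)diphenylsilane, CC(C)(C)[Si](Cl)(c1ccccc1)c1ccccc1
Why: Imidazole-mediated silylation of the primary alcohol, too weakly basic to epimerise C2; this silyl group should survive singlet oxygen, diimide, dilute acid and a phosphonate carbanion, and its aryl rings give a UV handle for the later isomer separation.

Step 2
Reactants: 2 methyl (2R)-3-[(tert-butyldiphenylsilyl)oxy]-2-methylpropanoate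
Product: 3 (2S)-3-[(tert-butyldiphenylsilyl)oxy]-2-methylpropan-1-ol
Conditions: i-Bu2AlH (2.5 equiv), CH2Cl2, −78 → 0 °C; aq. potassium sodium tartrate
Reagents that add atoms: none
Why: Hydride reduction of the ester to the primary alcohol with the silyl ether untouched; the stereocentre is not involved and only its label changes.

Step 3
Reactants: 3 (2S)-3-[(tert-butyldiphenylsilyl)oxy]-2-methylpropan-1-ol
Product: 4 5-({(2R)-3-[(tert-butyldiphenylsilyl)oxy]-2-methylpropyl}sulfanyl)-1-phenyl-1H-tetrazole
Conditions: 1-phenyl-1H-tetrazole-5-thiol, PPh3, DIAD, THF, 0 °C → rt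
Reagents that add atoms: 1-phenyl-1H-tetrazole-5-thiol, Sc1nnnn1-c1ccccc1
Why: Mitsunobu thioetherification of an unhindered primary alcohol with an acidic heteroaryl thiol; the C–S bond forms at the future C3, one carbon away from the stereocentre, which therefore cannot invert.

Step 4
Reactants: 4 5-({(2R)-3-[(tert-butyldiphenylsilyl)oxy]-2-methylpropyl}sulfanyl)-1-phenyl-1H-tetrazole
Product: 5 5-({(2R)-3-[(tert-butyldiphenylsilyl)oxy]-2-methylpropyl}sulfonyl)-1-phenyl-1H-tetrazole
Conditions: (NH4)6Mo7O24·4H2O (cat.), 30% aq. H2O2, EtOH, 0 °C → rt
Reagents that add atoms: hydrogen peroxide, OO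
Why: Molybdate-catalysed peroxide oxidation of the sulfide to the sulfone needed for the Julia–Kocienski olefination; the silyl ether tolerates the mildly acidic medium.

Step 5
Reactants: 6 geranyl acetate, (2E)-3,7-dimethylocta-2,6-dien-1-yl acetate
Product: 8 (2E)-6,6-dimethoxy-3-methylhex-2-en-1-yl acetate, via (2E)-3-methyl-6-oxohex-2-en-1-yl acetate 7 (not isolated)
Conditions: O3 (1 equiv), CH2Cl2/MeOH, −78 °C; Me2S, −78 °C → rt; then HC(OMe)3, PPTS (cat.), rt
Reagents that add atoms: trimethyl orthoformate, COC(OC)OC (the two methoxy groups of 8); ozone, [O-][O+]=O (carbonyl oxygen of 7 only)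
Why: Ozone cleaves the electron-rich distal alkene much faster than the alkene deactivated by the allylic acetate, and stoichiometric dosing stops the reaction there. Reductive work-up gives aldehyde 7, which acid-catalysed acetalisation (orthoformate as water scavenger) converts in the same flask into 8 with the E alkene untouched.

Step 6
Reactants: 8 (2E)-6,6-dimethoxy-3-methylhex-2-en-1-yl acetate
Product: 9 (2E)-6,6-dimethoxy-3-methylhex-2-en-1-ol
Conditions: K2CO3 (0.2 equiv), MeOH, rt
Reagents that add atoms: none
Why: Carbonate-catalysed transesterification of the acetate with methanol; the acetal and the alkene geometry are stable to mild base.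

Step 7
Reactants: 9 (2E)-6,6-dimethoxy-3-methylhex-2-en-1-ol
Product: 10 (2E)-6,6-dimethoxy-3-methylhex-2-enal
Conditions: MnO2 (activated, excess), CH2Cl2, rt
Reagents that add atoms: none
Why: Heterogeneous MnO2 oxidation is selective for the allylic alcohol, neutral enough for the acetal, and keeps the E geometry of the alkene that becomes C5=C6.

Step 8
Reactants: 5 5-({(2R)-3-[(tert-butyldiphenylsilyl)oxy]-2-methylpropyl}sulfonyl)-1-phenyl-1H-tetrazole; 10 (2E)-6,6-dimethoxy-3-methylhex-2-enal
Product: 12 tert-butyl{[(2S,3E,5E)-9,9-dimethoxy-2,6-dimethylnona-3,5-dien-1-yl]oxy}diphenylsilane, via potassium sulfonyl carbanion 11 (not isolated)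
Conditions: 5 (1.2 equiv), KN(SiMe3)2 (1.1 equiv), DME, −60 °C; then 10, −60 °C → rt
Reagents that add atoms: none
Why: Julia–Kocienski olefination: 11 adds to the enal, the tetrazolyl group migrates to oxygen (Smiles rearrangement) and anti-elimination of SO2 and tetrazolate forms C3=C4, the phenyltetrazolyl sulfone with a potassium base in an ether solvent favouring E. The carbanion is β to C2, so that centre cannot epimerise, and no allyl anion spans C5=C6, so its E geometry is carried over from 6. Any minor 3Z isomer is removed by chromatography.

Step 9
Reactants: 12 tert-butyl{[(2S,3E,5E)-9,9-dimethoxy-2,6-dimethylnona-3,5-dien-1-yl]oxy}diphenylsilane; 13 dioxygen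
Product: 14 tert-butyl{(2R)-2-[(3S,6S)-6-(3,3-dimethoxypropyl)-6-methyl-3,6-dihydro-1,2-dioxin-3-yl]propoxy}diphenylsilane
Conditions: O2 (bubbled), 5,10,15,20-tetraphenylporphyrin (cat.), visible light, CH2Cl2, −78 °C; chromatographic separation from the facial isomer
Reagents that add atoms: none
Why: Energy transfer from the photoexcited porphyrin converts 13 into singlet oxygen, which adds to the s-cis rotamer of the C3=C4–C5=C6 diene in a concerted, suprafacial [4+2] cycloaddition, forming O2–C3 and O1–C6 and moving the double bond to C4=C5. The closest known reaction type is the dye-sensitised photooxygenation of acyclic 1,3-dienes to 3,6-dihydro-1,2-dioxines, including dienes with two substituents at one terminus. The six-membered ring is closed by cycloaddition (4π of the diene plus 2π of O2), both C–O bonds arising in one step and not by a ring-closing substitution. The relative configuration of the new stereocentres C3 and C6 is controlled by the diene geometry: in the E,E-diene the C2 arm and the C7 chain are outside and the C6 methyl and C3–H inside, so suprafacial addition places the two chains cis. The absolute sense at C3 and C6 depends on which diene face is attacked and is controlled only by the C2 stereocentre; the required isomer arises by attack anti to the C2 methyl in the rotamer with C1 anti to C4, but an E-alkene exerts little allylic strain, so the preference should be modest and the two cis adducts are to be separated by chromatography. The step needs chemoselectivity for [4+2] over the Schenck ene reaction at the trisubstituted C5=C6 alkene (allylic hydrogens on the C6 methyl and on C7) and over [2+2]; the E,E geometry keeps the s-cis rotamer reachable despite the inside methyl, and low temperature with a non-polar aprotic solvent disfavours the more polar ene pathway. Acetal and silyl ether are inert to singlet oxygen, and amines are excluded so that the allylic C3–H of 14 is not removed in a Kornblum–DeLaMare fragmentation.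

Step 10
Reactants: 14 tert-butyl{(2R)-2-[(3S,6S)-6-(3,3-dimethoxypropyl)-6-methyl-3,6-dihydro-1,2-dioxin-3-yl]propoxy}diphenylsilane
Product: 15 tert-butyl{(2R)-2-[(3S,6R)-6-(3,3-dimethoxypropyl)-6-methyl-1,2-dioxan-3-yl]propoxy}diphenylsilane
Conditions: KO2CN=NCO2K (excess), AcOH, CH2Cl2, 0 °C → rt
Reagents that add atoms: none
Why: Diimide made in the flask transfers H2 to C4=C5 in a concerted syn fashion without reducing the O–O bond, which catalytic hydrogenation would cleave. The weakly acidic medium avoids base-induced fragmentation at the allylic C3–H; no stereocentre is created.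

Step 11
Reactants: 15 tert-butyl{(2R)-2-[(3S,6R)-6-(3,3-dimethoxypropyl)-6-methyl-1,2-dioxan-3-yl]propoxy}diphenylsilane
Product: 16 tert-butyl{(2R)-2-[(3S,6R)-6-methyl-6-(3-oxopropyl)-1,2-dioxan-3-yl]propoxy}diphenylsilane
Conditions: 1 M aq. HCl, THF, 0 °C → rt
Reagents that add atoms: water, O
Why: Acid-catalysed hydrolysis of the dimethyl acetal to the C9 aldehyde; the dialkyl peroxide and the primary aryl silyl ether are stable to dilute aqueous acid at room temperature.

Step 12
Reactants: 17 ethyl 5-bromopentanoate
Product: 19 6-bromo-2-methylhexan-2-ol, via 6-bromohexan-2-one 18 (not isolated)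
Conditions: MeMgBr (2.3 equiv), THF, −78 → 0 °C; aq. NH4Cl
Reagents that add atoms: methylmagnesium bromide, C[Mg]Br
Why: Twofold Grignard addition to the ester through ketone 18 gives the tertiary alcohol (C14 with both methyl groups). At low temperature carbonyl addition is far faster than substitution of the primary bromide, and a cold quench keeps the alkoxide from cyclising onto the bromide carbon.

Step 13
Reactants: 19 6-bromo-2-methylhexan-2-ol
Product: 20 [(6-bromo-2-methylhexan-2-yl)oxy]triethylsilane
Conditions: Et3SiOTf, 2,6-lutidine, CH2Cl2, −78 → 0 °C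
Reagents that add atoms: triethylsilyl trifluoromethanesulfonate, CC[Si](CC)(CC)OS(=O)(=O)C(F)(F)F
Why: A silyl triflate with a hindered pyridine base silylates the tertiary alcohol, which must be masked before the phosphonate is deprotonated; the triethylsilyl group is chosen so that it leaves together with the other silyl ether in step 16.

Step 14
Reactants: 20 [(6-bromo-2-methylhexan-2-yl)oxy]triethylsilane
Product: 21 diethyl {5-methyl-5-[(triethylsilyl)oxy]hexyl}phosphonate
Conditions: P(OEt)3 (neat, excess), 150 °C, EtBr distilled off
Reagents that add atoms: triethyl phosphite, CCOP(OCC)OCC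
Why: Michaelis–Arbuzov reaction of the primary bromide: substitution by phosphorus, then dealkylation of the phosphonium ion by bromide; the tertiary silyl ether is stable in the neutral melt.

Step 15
Reactants: 21 diethyl {5-methyl-5-[(triethylsilyl)oxy]hexyl}phosphonate; 16 tert-butyl{(2R)-2-[(3S,6R)-6-methyl-6-(3-oxopropyl)-1,2-dioxan-3-yl]propoxy}diphenylsilane
Product: 23 tert-butyl{(2R)-2-[6-{4-(diethoxyphosphoryl)-3-hydroxy-8-methyl-8-[(triethylsilyl)oxy]nonyl}-6-methyl-1,2-dioxan-3-yl]propoxy}diphenylsilane (C2, C3 and C6 arranged as in 16; mixture at C9 and C10), via lithiated phosphonate 22 (not isolated)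
Conditions: 21 (1.4 equiv), n-BuLi (1.3 equiv), THF, −78 °C; then 16, −78 °C; aq. NH4Cl at −78 °C
Reagents that add atoms: none
Why: Deprotonation α to phosphorus gives 22, which adds to the aldehyde as in the first stage of a Horner–Wadsworth–Emmons reaction; without a second anion-stabilising group the β-hydroxyphosphonate does not eliminate and is isolated. The excess of 21 over base keeps free butyllithium away from the peroxide, and at −78 °C addition to the aldehyde should be much faster than attack on the hindered O–O bond.

Step 16
Reactants: 23 the bis-silylated β-hydroxyphosphonate of step 15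
Product: 24 (2R)-2-{6-[4-(diethoxyphosphoryl)-3,8-dihydroxy-8-methylnonyl]-6-methyl-1,2-dioxan-3-yl}propan-1-ol (C2, C3 and C6 arranged as in 16; mixture at C9 and C10)
Conditions: HF·pyridine (excess), pyridine, THF, 0 °C → rt
Reagents that add atoms: none
Why: Fluoride-mediated cleavage of both silyl ethers in one operation (the tertiary triethylsilyl ether quickly, the primary aryl silyl ether more slowly). Buffered hydrogen fluoride is neither basic enough to fragment the peroxide nor acidic enough to dehydrate the tertiary alcohol.

Step 17
Reactants: 24 the triol of step 16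
Product: 25 (2S)-2-{(3S,6R)-6-[4-(diethoxyphosphoryl)-8-hydroxy-8-methyl-3-oxononyl]-6-methyl-1,2-dioxan-3-yl}propanal (mixture at C10)
Conditions: Dess–Martin periodinane (3 equiv), CH2Cl2, 0 °C → rt; used crude
Reagents that add atoms: none
Why: Dess–Martin oxidation converts the C9 carbinol into the ketone and the C1 alcohol into the aldehyde in one operation; the tertiary C14 alcohol cannot be oxidised and the peroxide is inert to the iodine reagent. The non-basic conditions limit epimerisation at C2, and the aldehyde is used at once.

Step 18
Reactants: 25 the keto aldehyde of step 17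
Product: 26 (2S)-2-{(3S,6R)-6-[4-(diethoxyphosphoryl)-8-hydroxy-8-methyl-3-oxononyl]-6-methyl-1,2-dioxan-3-yl}propanoic acid (mixture at C10)
Conditions: NaClO2, NaH2PO4, 2-methylbut-2-ene, t-BuOH/H2O, 0 °C → rt
Reagents that add atoms: sodium chlorite, [Na+].[O-]Cl=O
Why: Pinnick oxidation of the aldehyde to the acid with an alkene as hypochlorite scavenger; the buffered, weakly acidic medium should not epimerise C2, and ketone, phosphonate, peroxide and tertiary alcohol are untouched.

Step 19
Reactants: 26 the keto acid of step 18
Product: 27 methyl (2S)-2-{(3S,6R)-6-[4-(diethoxyphosphoryl)-8-hydroxy-8-methyl-3-oxononyl]-6-methyl-1,2-dioxan-3-yl}propanoate (mixture at C10)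
Conditions: Me3SiCHN2 (hexanes), toluene/MeOH (4:1), 0 °C
Reagents that add atoms: (trimethylsilyl)diazomethane, C[Si](C)(C)C=[N+]=[N-]
Why: Methyl ester formation by protonation of the diazo reagent and capture of the methyldiazonium ion by the carboxylate; it is specific for the acid, since the β-ketophosphonate and the tertiary alcohol are far too weakly acidic. No base is used, so the β-peroxy ester cannot open by E1cB.

Step 20
Reactants: 27 the β-ketophosphonate methyl ester of step 19
Product: 28 aikupikoxide D, methyl (2S)-2-[(3S,6R)-6-(8-hydroxy-8-methyl-4-methylidene-3-oxononyl)-6-methyl-1,2-dioxan-3-yl]propanoate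
Conditions: 37% aq. HCHO, K2CO3, THF/H2O, 0 °C → rt
Reagents that add atoms: formaldehyde, C=O
Why: Horner–Wadsworth–Emmons methylenation: carbonate removes only the doubly activated C10–H, the anion adds to formaldehyde and the adduct collapses to the C10=CH2 enone and diethyl phosphate, the phosphonate dictating C10 over C8. The enone is made last because it is the most fragile group, and a weak base at room temperature should spare the ester, C2 and the peroxide.

## Compound list

1 | methyl (2R)-3-hydroxy-2-methylpropanoate | COC(=O)[C@H](C)CO | starting material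
2 | methyl (2R)-3-[(tert-butyldiphenylsilyl)oxy]-2-methylpropanoate | COC(=O)[C@H](C)CO[Si](c1ccccc1)(c1ccccc1)C(C)(C)C | intermediate
3 | (2S)-3-[(tert-butyldiphenylsilyl)oxy]-2-methylpropan-1-ol | OC[C@H](C)CO[Si](c1ccccc1)(c1ccccc1)C(C)(C)C | intermediate
4 | 5-({(2R)-3-[(tert-butyldiphenylsilyl)oxy]-2-methylpropyl}sulfanyl)-1-phenyl-1H-tetrazole | c1ccccc1-n1nnnc1SC[C@H](C)CO[Si](c1ccccc1)(c1ccccc1)C(C)(C)C | intermediate
5 | 5-({(2R)-3-[(tert-butyldiphenylsilyl)oxy]-2-methylpropyl}sulfonyl)-1-phenyl-1H-tetrazole | c1ccccc1-n1nnnc1S(=O)(=O)C[C@H](C)CO[Si](c1ccccc1)(c1ccccc1)C(C)(C)C | intermediate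
6 | geranyl acetate, (2E)-3,7-dimethylocta-2,6-dien-1-yl acetate | CC(C)=CCC/C(C)=C/COC(C)=O | starting material
7 | (2E)-3-methyl-6-oxohex-2-en-1-yl acetate (not isolated) | O=CCC/C(C)=C/COC(C)=O | intermediate
8 | (2E)-6,6-dimethoxy-3-methylhex-2-en-1-yl acetate | COC(OC)CC/C(C)=C/COC(C)=O | intermediate
9 | (2E)-6,6-dimethoxy-3-methylhex-2-en-1-ol | COC(OC)CC/C(C)=C/CO | intermediate
10 | (2E)-6,6-dimethoxy-3-methylhex-2-enal | COC(OC)CC/C(C)=C/C=O | intermediate
11 | potassium salt of the α-sulfonyl carbanion of 5 (not isolated) | [K+].c1ccccc1-n1nnnc1S(=O)(=O)[CH-][C@H](C)CO[Si](c1ccccc1)(c1ccccc1)C(C)(C)C | intermediate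
12 | tert-butyl{[(2S,3E,5E)-9,9-dimethoxy-2,6-dimethylnona-3,5-dien-1-yl]oxy}diphenylsilane | COC(OC)CC/C(C)=C/C=C/[C@H](C)CO[Si](c1ccccc1)(c1ccccc1)C(C)(C)C | intermediate
13 | dioxygen | O=O | starting material
14 | tert-butyl{(2R)-2-[(3S,6S)-6-(3,3-dimethoxypropyl)-6-methyl-3,6-dihydro-1,2-dioxin-3-yl]propoxy}diphenylsilane | COC(OC)CC[C@@]1(C)C=C[C@@H]([C@H](C)CO[Si](c2ccccc2)(c2ccccc2)C(C)(C)C)OO1 | intermediate
15 | tert-butyl{(2R)-2-[(3S,6R)-6-(3,3-dimethoxypropyl)-6-methyl-1,2-dioxan-3-yl]propoxy}diphenylsilane | COC(OC)CC[C@@]1(C)CC[C@@H]([C@H](C)CO[Si](c2ccccc2)(c2ccccc2)C(C)(C)C)OO1 | intermediate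
16 | tert-butyl{(2R)-2-[(3S,6R)-6-methyl-6-(3-oxopropyl)-1,2-dioxan-3-yl]propoxy}diphenylsilane | O=CCC[C@@]1(C)CC[C@@H]([C@H](C)CO[Si](c2ccccc2)(c2ccccc2)C(C)(C)C)OO1 | intermediate
17 | ethyl 5-bromopentanoate | CCOC(=O)CCCCBr | starting material
18 | 6-bromohexan-2-one (not isolated) | CC(=O)CCCCBr | intermediate
19 | 6-bromo-2-methylhexan-2-ol | CC(C)(O)CCCCBr | intermediate
20 | [(6-bromo-2-methylhexan-2-yl)oxy]triethylsilane | CC[Si](CC)(CC)OC(C)(C)CCCCBr | intermediate
21 | diethyl {5-methyl-5-[(triethylsilyl)oxy]hexyl}phosphonate | CCOP(=O)(OCC)CCCCC(C)(C)O[Si](CC)(CC)CC | intermediate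
22 | α-lithio derivative of 21 (not isolated) | [Li+].CCOP(=O)(OCC)[CH-]CCCC(C)(C)O[Si](CC)(CC)CC | intermediate
23 | tert-butyl{(2R)-2-[6-{4-(diethoxyphosphoryl)-3-hydroxy-8-methyl-8-[(triethylsilyl)oxy]nonyl}-6-methyl-1,2-dioxan-3-yl]propoxy}diphenylsilane, C9/C10 mixture | CCOP(=O)(OCC)C(CCCC(C)(C)O[Si](CC)(CC)CC)C(O)CC[C@@]1(C)CC[C@@H]([C@H](C)CO[Si](c2ccccc2)(c2ccccc2)C(C)(C)C)OO1 | intermediate
24 | (2R)-2-{6-[4-(diethoxyphosphoryl)-3,8-dihydroxy-8-methylnonyl]-6-methyl-1,2-dioxan-3-yl}propan-1-ol, C9/C10 mixture | CCOP(=O)(OCC)C(CCCC(C)(C)O)C(O)CC[C@@]1(C)CC[C@@H]([C@H](C)CO)OO1 | intermediate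
25 | (2S)-2-{(3S,6R)-6-[4-(diethoxyphosphoryl)-8-hydroxy-8-methyl-3-oxononyl]-6-methyl-1,2-dioxan-3-yl}propanal, C10 mixture | CCOP(=O)(OCC)C(CCCC(C)(C)O)C(=O)CC[C@@]1(C)CC[C@@H]([C@H](C)C=O)OO1 | intermediate
26 | (2S)-2-{(3S,6R)-6-[4-(diethoxyphosphoryl)-8-hydroxy-8-methyl-3-oxononyl]-6-methyl-1,2-dioxan-3-yl}propanoic acid, C10 mixture | CCOP(=O)(OCC)C(CCCC(C)(C)O)C(=O)CC[C@@]1(C)CC[C@@H]([C@H](C)C(=O)O)OO1 | intermediate
27 | methyl (2S)-2-{(3S,6R)-6-[4-(diethoxyphosphoryl)-8-hydroxy-8-methyl-3-oxononyl]-6-methyl-1,2-dioxan-3-yl}propanoate, C10 mixture | CCOP(=O)(OCC)C(CCCC(C)(C)O)C(=O)CC[C@@]1(C)CC[C@@H]([C@H](C)C(=O)OC)OO1 | intermediate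
28 | aikupikoxide D, methyl (2S)-2-[(3S,6R)-6-(8-hydroxy-8-methyl-4-methylidene-3-oxononyl)-6-methyl-1,2-dioxan-3-yl]propanoate | C=C(CCCC(C)(C)O)C(=O)CC[C@@]1(C)CC[C@@H]([C@H](C)C(=O)OC)OO1 | target

## Step count and risk

Total step count: 20. Longest linear sequence: 14 steps (steps 1–4, 8–11 and 15–20, from 1).

**Step 9 (key step).** The most likely failure is poor discrimination between the two diene faces. C2 exerts little allylic strain on an E-alkene, and in the rotamer with C2–H eclipsing C3=C4 the bulky silyloxymethyl group lies on the very face that has to be oxygenated. Diversion into the ene pathway is a second risk, because the inside C6 methyl raises the energy of the s-cis rotamer.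

Fallback: replace steric control by hydrogen-bond delivery. Setting out from 12, fluoride (Bu4NF, THF) removes the silyl group to give (2S,3E,5E)-9,9-dimethoxy-2,6-dimethylnona-3,5-dien-1-ol F1. Sensitised photooxygenation of F1 in a non-polar solvent at low temperature, where the C1 hydroxyl can hydrogen-bond to the incoming oxygen and steer it to the face it occupies, would give the hydroxy dihydrodioxine (2R)-2-[(3S,6S)-6-(3,3-dimethoxypropyl)-6-methyl-3,6-dihydro-1,2-dioxin-3-yl]propan-1-ol F2. Diimide reduction as in step 10 gives the saturated alcohol (2R)-2-[(3S,6R)-6-(3,3-dimethoxypropyl)-6-methyl-1,2-dioxan-3-yl]propan-1-ol F3. Silylation (t-BuPh2SiCl, imidazole), done only after the base-sensitive ring alkene is gone, comes back to the route at 15.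

**Step 8.** The most likely failure is loss of geometric purity, through incomplete E-selectivity in the elimination or through base-mediated γ-deprotonation of the enal, which would scramble C5=C6. A 3Z-diene cannot reach the s-cis rotamer and would only feed the ene pathway.

Fallback: reverse the polarity of the coupling. Setting out from 3, Dess–Martin oxidation gives (2R)-3-[(tert-butyldiphenylsilyl)oxy]-2-methylpropanal F4. Setting out from 9, Mitsunobu thioetherification with 1-phenyl-1H-tetrazole-5-thiol gives 5-{[(2E)-6,6-dimethoxy-3-methylhex-2-en-1-yl]sulfanyl}-1-phenyl-1H-tetrazole F5, and molybdate/H2O2 oxidation gives 5-{[(2E)-6,6-dimethoxy-3-methylhex-2-en-1-yl]sulfonyl}-1-phenyl-1H-tetrazole F6. Adding KN(SiMe3)2 at −78 °C to a mixture of F6 and F4 (Barbier mode, so that the allyl anion is trapped as it forms and F4 has little time to epimerise) comes back to the route at 12.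

**Step 15.** The most likely failure is attack of the carbanion on the O–O bond, or deprotonation at C3–H followed by ring fragmentation, competing with addition to the aldehyde.

Fallback: make the C9–C10 bond before the peroxide exists. Setting out from 12, mild acid hydrolysis (PPTS, acetone/H2O) gives (4E,6E,8S)-9-[(tert-butyldiphenylsilyl)oxy]-4,8-dimethylnona-4,6-dienal F7. Addition of 22 gives the dienyl β-hydroxyphosphonate F8. Photooxygenation as in step 9 gives the dihydrodioxine β-hydroxyphosphonate F9, and diimide reduction as in step 10 comes back to the route at 23. The facial isomers would then be separated later, at 25 or at 28, once the C9/C10 mixture has been removed.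

**Step 17.** The most likely failure is epimerisation at C2, or E1cB opening of the peroxide ring, while the β-peroxy aldehyde is handled.

Fallback: never accumulate the aldehyde. Setting out from 23, Dess–Martin oxidation of the C9 carbinol alone gives the bis-silylated β-ketophosphonate F10. HF·pyridine then gives the keto alcohol F11. A direct alcohol-to-acid oxidation (TEMPO, PhI(OAc)2, MeCN/H2O), in which the aldehyde hydrate is oxidised as fast as it forms, comes back to the route at 26.

**Step 20.** The most likely failure is deprotonation at C2 of the β-peroxy ester by the carbonate, with ring opening, or conjugate addition to the new enone during a slow reaction.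

Fallback: methylenate at the carboxylate stage, where C2–H is far less acidic. Setting out from 26, the same formaldehyde/K2CO3 treatment gives the enone acid (2S)-2-[(3S,6R)-6-(8-hydroxy-8-methyl-4-methylidene-3-oxononyl)-6-methyl-1,2-dioxan-3-yl]propanoic acid F12. Esterification with CH3I and KHCO3 in DMF comes back to the route at 28; a diazoalkane is avoided here because it could add to the enone.

## Further compounds

F1 | step 9 | (2S,3E,5E)-9,9-dimethoxy-2,6-dimethylnona-3,5-dien-1-ol | COC(OC)CC/C(C)=C/C=C/[C@H](C)CO
F2 | step 9 | (2R)-2-[(3S,6S)-6-(3,3-dimethoxypropyl)-6-methyl-3,6-dihydro-1,2-dioxin-3-yl]propan-1-ol | COC(OC)CC[C@@]1(C)C=C[C@@H]([C@H](C)CO)OO1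
F3 | step 9 | (2R)-2-[(3S,6R)-6-(3,3-dimethoxypropyl)-6-methyl-1,2-dioxan-3-yl]propan-1-ol | COC(OC)CC[C@@]1(C)CC[C@@H]([C@H](C)CO)OO1
F4 | step 8 | (2R)-3-[(tert-butyldiphenylsilyl)oxy]-2-methylpropanal | O=C[C@H](C)CO[Si](c1ccccc1)(c1ccccc1)C(C)(C)C
F5 | step 8 | 5-{[(2E)-6,6-dimethoxy-3-methylhex-2-en-1-yl]sulfanyl}-1-phenyl-1H-tetrazole | COC(OC)CC/C(C)=C/CSc1nnnn1-c1ccccc1
F6 | step 8 | 5-{[(2E)-6,6-dimethoxy-3-methylhex-2-en-1-yl]sulfonyl}-1-phenyl-1H-tetrazole | COC(OC)CC/C(C)=C/CS(=O)(=O)c1nnnn1-c1ccccc1
F7 | step 15 | (4E,6E,8S)-9-[(tert-butyldiphenylsilyl)oxy]-4,8-dimethylnona-4,6-dienal | O=CCC/C(C)=C/C=C/[C@H](C)CO[Si](c1ccccc1)(c1ccccc1)C(C)(C)C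
F8 | step 15 | dienyl β-hydroxyphosphonate (diene of 12 with C9 as CH(OH) bonded to the phosphonate carbon of 21; C9/C10 mixture) | CCOP(=O)(OCC)C(CCCC(C)(C)O[Si](CC)(CC)CC)C(O)CC/C(C)=C/C=C/[C@H](C)CO[Si](c1ccccc1)(c1ccccc1)C(C)(C)C
F9 | step 15 | dihydrodioxine β-hydroxyphosphonate (C4=C5 unsaturated form of 23; C9/C10 mixture) | CCOP(=O)(OCC)C(CCCC(C)(C)O[Si](CC)(CC)CC)C(O)CC[C@@]1(C)C=C[C@@H]([C@H](C)CO[Si](c2ccccc2)(c2ccccc2)C(C)(C)C)OO1
F10 | step 17 | bis-silylated β-ketophosphonate (C9 ketone of 23; C10 mixture) | CCOP(=O)(OCC)C(CCCC(C)(C)O[Si](CC)(CC)CC)C(=O)CC[C@@]1(C)CC[C@@H]([C@H](C)CO[Si](c2ccccc2)(c2ccccc2)C(C)(C)C)OO1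
F11 | step 17 | keto alcohol (C9 ketone, free C1 and C14 alcohols; C10 mixture) | CCOP(=O)(OCC)C(CCCC(C)(C)O)C(=O)CC[C@@]1(C)CC[C@@H]([C@H](C)CO)OO1
F12 | step 20 | (2S)-2-[(3S,6R)-6-(8-hydroxy-8-methyl-4-methylidene-3-oxononyl)-6-methyl-1,2-dioxan-3-yl]propanoic acid | C=C(CCCC(C)(C)O)C(=O)CC[C@@]1(C)CC[C@@H]([C@H](C)C(O)=O)OO1
A1 | alternative 1 | 1,2-dioxane carboxylic acid with a C7,C8-diol on C6 (product of the lactone opening) | OC[C@H](O)[C@@]1(C)CC[C@@H]([C@H](C)C(O)=O)OO1
A2 | alternative 1 | cis-β-lactone (C1–C3) carrying the tertiary C6 hydroperoxide and the C7,C8-diol | OC[C@H](O)[C@@](OO)(C)CC[C@@H]1[C@H](C)C(=O)O1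
A3 | alternative 2 | 1,2-dioxane with a C7,C8-diol on C6 and the C1 silyl ether (product of the epoxide opening) | OC[C@H](O)[C@@]1(C)CC[C@@H]([C@H](C)CO[Si](c2ccccc2)(c2ccccc2)C(C)(C)C)OO1
A4 | alternative 2 | C3 hydroperoxide with a C6,C7-epoxy C8-alcohol and the C1 silyl ether | OC[C@@H]1O[C@@]1(C)CC[C@H](OO)[C@H](C)CO[Si](c2ccccc2)(c2ccccc2)C(C)(C)C
A5 | alternative 3 | 3,6-dihydro-1,2-dioxine methyl ester with a C9 silyl ether (product of the ring-closing metathesis) | CC(C)(C)[Si](c1ccccc1)(c1ccccc1)OCCC[C@@]1(C)C=C[C@@H]([C@H](C)C(=O)OC)OO1
A6 | alternative 3 | acyclic bis-allylic peroxide with vinyl groups on C3 and C6 | CC(C)(C)[Si](c1ccccc1)(c1ccccc1)OCCC[C@@](OO[C@@H](C=C)[C@H](C)C(=O)OC)(C)C=C
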